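The chair opened by putting the flask on the table: substrate and coupling partner, closed and stirred, giving the target.

| setting | alpha | epsilon | beta | flask |
|---|---|---|---|---|
| substrate | 22 mM | 22 mM | 44 mM | 22 mM |
| coupling partner | 2.1 equiv | 3.3 equiv | 1.5 equiv | 1.50 equiv |
| remark | run made earlier | run made earlier | run made earlier |  |
| time |  |  |  | 3.0 d |

| run | time / d | target / % | substrate / % |
|---|---|---|---|
| alpha | 0.250 | 67 | 29 |
| alpha | 0.833 | 67 | 32 |
| alpha | 1.25 | 69 | 31 |
| alpha | 2.00 | 70 | 30 |
| alpha | 3.00 | 67 | 33 |
| epsilon | 0.625 | 77 | 23 |
| epsilon | 1.25 | 78 | 22 |
| epsilon | 1.67 | 77 | 26 |
| epsilon | 2.50 | 80 | 26 |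
| epsilon | 3.00 | 79 | 24 |
| beta | 0.250 | 58 | 41 |
| beta | 0.833 | 60 | 39 |
| beta | 1.25 | 61 | 42 |
| beta | 2.00 | 61 | 40 |
| beta | 3.00 | 59 | 41 |

(scatter of a reading: 1.5 percentage points)

- the reaction counts as stopped when no species that holds the substrate changes by six tenths of a point or more over the second half of the time

- the state of affairs at 3.0 d: stopped, and by what, or still going (it is still moving / forward and back rates have come level / all of the substrate has reacted / the coupling partner has run out first)
- the target standing at 3.0 d, as a percentage of the substrate charged

The chair noted that the alpha run, at the flask's substrate charge, is already flat at 0.250 d, far shorter than the 3.0 d asked, so the question is where the flask stops, not how fast it gets there.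

I, taking the minutes, proposed to follow what stays behind rather than what is made. Averaged over their readings, the substrate stands at 31.0 % in alpha, 24.2 % in epsilon and 40.6 % in beta. Multiplying each by one plus its equivalents of coupling partner gives 0.961, 1.04 and 1.02, readings near one, and beta does not stray at twice the concentration.

I therefore committed the flask, at 1.50 equiv, to 40.0 % of its substrate unreacted at the stop: the left fraction, one divided by one plus the equivalents of partner. That puts the target at 60.0 %. No run reads the partner, so I left open what stops the flask.

The forecast's maker gave 60 % of target and the state "forward and back rates have come level", writing: “This points to equilibrium, not exhaustion of a reagent”. Our numbers agree, but both rest on the same readings, so the chair recorded no check.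

The flask stood at 60.0 % of target at 3.0 d.

    substrate + coupling partner → target (k = 3.10 M⁻¹ min⁻¹)
    2 coupling partner → side product (k = 3.10 M⁻¹ min⁻¹)
    substrate → decomposition product (k = 6.60 × 10⁻⁶ min⁻¹)

Its state at that time was not that forward and back rates have come level but that the coupling partner has run out first, with 0 % of the partner's charge there at 3.00 d. The left fraction of 40.0 % stands beside 39 % of substrate in the flask at 3.00 d. For a neighbour flask with 0.600 equiv of partner, the same rule gives 62.5 %, and that neighbour held 60.7 % of its substrate at 3.00 d.

The data are simulated from invented constants; noise was put on by code.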